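## The problem

Cladonaphchrom A (22) is a 2-methylchroman with a 4,5-dimethoxynaphthalen-1-yl group at C4 and a free hydroxyl at C5 of its benzo ring (ring A). Because the peri-dioxygenated naphthalene can be bought, the synthesis has to make the pyran ring and the bonds around C4. The two stereocentres, C2 (R) and C4 (S), are 1,3-related across the pyran ring, with methyl and naphthyl trans. C2 is a non-acidic secondary ether carbon that cannot be corrected later, so its absolute configuration must be brought in securely. C4 is doubly benzylic, can be made late and can be equilibrated; since the C5 oxygen is peri to C4, a pseudoequatorial naphthyl would be pressed against it, so with methyl equatorial the trans isomer should be the stable one, and C2 can control C4 but not the reverse. The sensitive parts are the electron-rich 1,8-dimethoxynaphthalene (oxidants, electrophiles, strong Lewis acids), its two methyl ethers, which must stay while the C5 phenol is freed (so C5 needs an orthogonal protecting group), and the oxidizable C4–H bond. The feature that opens the key step is the contiguous triad C5–C4a–C8a of ring A, carrying oxygen, carbon (C4) and oxygen (O1): a 3-alkoxybenzyne delivers this pattern, taking a nucleophile at the aryne carbon remote from the alkoxy group (C8a) and an electrophile at the carbon next to it (C4a).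

## Retrosynthesis

**22 ⇒ 21.** Only the O–CH2Ph bond at C5 is cut. Benzyl is chosen because hydrogenolysis leaves the two naphthyl methyl ethers, the pyran ether and C4–H alone; a third methyl ether would demand a selective demethylation, and a silyl ether would not survive the fluoride of the key step. The forward step must debenzylate without reducing the naphthalene.

**21 ⇒ 20 ⇒ 19.** The C4–H bond is traced back to a C4–OH bond. Carbinol 19 is what a carbonyl capture at C4 naturally gives, and its C4 configuration is irrelevant because ionization erases it. Compared with setting C4 by an asymmetric C–C bond formation, this leaves only one stereocentre (C2) to be made absolutely. The forward steps must reduce a doubly benzylic cation (19 to 20) and then let C2 steer C4 to the trans isomer by equilibration (20 to 21).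

**19 ⇒ 16 + 8.** Both bonds from the pyran ring to ring A, O1–C8a and C4–C4a, are cut together. The synthon for ring A is 3-(benzyloxy)benzyne 17, released from silyl triflate 16; the partner is the acyclic hydroxy ketone 8, which holds C2, C3, C4 and the whole naphthalene.
- Against cutting O1–C2 (Mitsunobu-type closure): that route inverts C2 and risks elimination, whereas here the C2–O bond is never broken.
- Against cutting C4–C4a alone (aryllithium plus ketone): the aryl ether would still have to be made, with regiocontrol on a resorcinol.
- The precursors are far simpler: an achiral arene and a ketone with one stereocentre taken from the chiral pool.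
- The forward reaction must arylate oxygen at the aryne carbon remote from the benzyloxy group, trap aryl anion 18 on the ketone before it is protonated, and do both faster than 8 suffers retro-aldol cleavage or dehydration.

**8 ⇒ 3 + 5.** The C1'–C(=O) bond is cut to an aryllithium (6, from bromide 3) and Weinreb amide 5. A Friedel–Crafts acylation of 2 would expose a β-oxygenated acyl chloride to a Lewis acid and invite elimination. The organolithium route fixes the position through the bromide and stops at the ketone. The hydroxyl is carried as its magnesium alkoxide 7, which saves a protection and a deprotection.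

**5 ⇒ 4 and 3 ⇒ 2 ⇒ 1.** Amide 5 is the aminolysis product of commercial ethyl (R)-3-hydroxybutanoate 4; the stereocentre is remote from the reacting carbonyl. Bromide 3 comes from para-bromination of 1,8-dimethoxynaphthalene 2, itself the bis-methyl ether of naphthalene-1,8-diol 1.

**16 ⇒ 14 ⇒ 10 ⇒ 9.** The C–Si and O–S bonds are cut. In carbamate 10 of 3-(benzyloxy)phenol 9, the position between the two oxygens is the one that both groups direct lithium to, so the silyl group goes where the aryne needs it. The carbamate is then exchanged for triflate in one flask. A bromophenol/retro-Brook route would need a statistical mono-benzylation of 2-bromoresorcinol.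

## Roads not taken

**Alternative 1:** The cut is through the naphthalene (C1'–C8a' and C4'–C4a'). The (2R,4R)-5-(benzyloxy)-4-(furan-2-yl)-2-methylchroman A2 would take up the boryl aryne A3 across its furan in a [4+2] cycloaddition to give the 1,4-epoxy-1,4-dihydronaphthalene A1. Bridge opening with aromatization, C–B oxidation, double O-methylation and debenzylation would follow.
- Merits: aryne–furan cycloadditions are among the most dependable aryne reactions. A boryl group next to the triple bond should orient addition to a 2-substituted furan so that boron ends peri to the unsubstituted bridgehead. No aldol-type intermediate is exposed to base.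
- Weak points: the aryne step builds a ring that is commercially available with both oxygens in place. At least four steps follow A1, and the acid-induced bridge opening must break the C–O bond at the substituted bridgehead only. Above all, A2 already contains the chroman with both stereocentres, so the real problem of the target is moved, not solved.
- Comparison: this road is better in the reliability of its key step. The chosen plan sets against it that its aryne step forms the ring that actually has to be made, and that the route is much shorter.

**Alternative 2:** The cut is C3–C4 and O1–C2. A chiral phosphoric acid would dehydrate diaryl carbinol A5 to ortho-quinone methide A6 and guide the inverse-demand oxa-Diels–Alder addition of 2-methoxypropene A7, giving 2-methoxy-2-methylchroman A4 with C4 set by the catalyst.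
- Merits: it is convergent and short, the symmetric 2,6-dihydroxyphenyl group makes either hydroxyl equivalent, and C4, the harder centre, is set directly by catalysis instead of by equilibration. In these respects it is better than the chosen plan.
- Weak points: A6 carries a bulky, strongly donating naphthyl group and two ortho substituents. The derived cation is so stabilized that an uncatalysed background reaction and loose ion pairing threaten the enantioselectivity. C2 emerges as a ketal carbon and must afterwards be reduced to C2–H with the correct relative configuration, a selectivity for which the axial naphthyl and axial hydride delivery pull in opposite directions.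
- Comparison: the chosen plan sets against it that its absolute configuration is bought (C2 from 4) and that C4 then follows from a bias built into the substrate, with no reliance on induction in an untested, crowded quinone methide.

**Alternative 3:** The cut is O1–C2, C2–C3 and C4–C1' in one operation. A chiral Brønsted acid would condense vinylphenol A9 with acetaldehyde A10 to an aryl oxocarbenium ion, the vinyl group would cyclize onto it, and 1,8-dimethoxynaphthalene 2 would trap the C4 cation to give pivalate A8.
- Merits: it is by far the shortest road. The nucleophile should enter the 2-substituted chromanyl cation anti to the methyl group, so the trans relationship would arise kinetically, without an equilibration; in this respect it is better than the chosen plan.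
- Weak points: the only source of absolute configuration is catalyst control in the addition to an oxocarbenium ion that carries nothing larger than a methyl group. Three components offer many competing pairings: 2 is nucleophilic enough to attack A10 or the oxocarbenium ion directly, A9 can dimerize or be hydroarylated, and A10 self-condenses.
- Comparison: the chosen plan sets against it bond formations that are separated and individually predictable, with a purchased stereocentre. The trans-selective Friedel–Crafts capture is kept as a fallback for the C4 problem.

Key step: step 8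

Assumption: with the C5 benzyloxy group peri to C4, the 2,4-trans isomer 21 (methyl equatorial, naphthyl pseudoaxial) is taken to be more stable than its cis epimer; steps 9 and 10 rest on this.
Remark: 19 and 20 are carried as C4-epimer mixtures, so their SMILES leave C4 undefined.

## Route

Step 1
Reactants: 1 naphthalene-1,8-diol
Product: 2 1,8-dimethoxynaphthalene
Conditions: NaH, MeI, DMF, 0 °C → rt
Reagents that add atoms: iodomethane, CI
Why: Double Williamson O-methylation (SN2); NaH in DMF removes both protons, overcoming the internal hydrogen bond of the mono-anion that slows the second methylation with weaker bases.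

Step 2
Reactants: 2 1,8-dimethoxynaphthalene
Product: 3 4-bromo-1,8-dimethoxynaphthalene
Conditions: NBS (1.0 equiv), MeCN, 0 °C → rt
Reagents that add atoms: N-bromosuccinimide, O=C1CCC(=O)N1Br
Why: Electrophilic aromatic bromination; each methoxy group directs para, so NBS in MeCN should brominate C4, and one equivalent at low temperature should stop before the 4,5-dibromide.

Step 3
Reactants: 4 ethyl (R)-3-hydroxybutanoate
Product: 5 (R)-3-hydroxy-N-methoxy-N-methylbutanamide
Conditions: MeNHOMe·HCl, i-PrMgCl, THF, −20 → 0 °C
Reagents that add atoms: N,O-dimethylhydroxylamine hydrochloride, CNOC.Cl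
Why: Ester aminolysis by the magnesium amide of N,O-dimethylhydroxylamine (Weinreb amide synthesis); the hydroxyl rides along as its magnesium alkoxide and the stereocentre, which is not alpha to the carbonyl, is untouched.

Step 4
Reactants: 3 4-bromo-1,8-dimethoxynaphthalene; 5 (R)-3-hydroxy-N-methoxy-N-methylbutanamide
Product: 8 (R)-1-(4,5-dimethoxynaphthalen-1-yl)-3-hydroxybutan-1-one, via (4,5-dimethoxynaphthalen-1-yl)lithium 6 (not isolated), via chloromagnesium alkoxide of the amide 7 (not isolated)
Conditions: 3, n-BuLi, THF, −78 °C; 5 pre-treated with i-PrMgCl (1.0 equiv), THF, −20 °C; combine, −78 → 0 °C; aq. NH4Cl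
Reagents that add atoms: none
Why: Bromine–lithium exchange followed by Weinreb ketone synthesis; the magnesium alkoxide masks the hydroxyl in the flask and the N-methoxy chelate holds the tetrahedral adduct until the quench, so neither over-addition nor retro-aldol cleavage should occur before the ketone is released in buffered water.

Step 5
Reactants: 9 3-(benzyloxy)phenol
Product: 10 3-(benzyloxy)phenyl isopropylcarbamate
Conditions: i-PrNCO, Et3N (cat.), CH2Cl2, rt
Reagents that add atoms: isopropyl isocyanate, CC(C)N=C=O
Why: Amine-catalysed addition of a phenol to an isocyanate (carbamoylation); the N-isopropyl carbamate is a strong ortho director and can later be removed under mild base.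

Step 6
Reactants: 10 3-(benzyloxy)phenyl isopropylcarbamate
Product: 14 3-(benzyloxy)-2-(trimethylsilyl)phenyl isopropylcarbamate, via N-silyl carbamate 11 (not isolated), via ortho-lithiated N-silyl carbamate 12 (not isolated), via N-silyl C-silyl carbamate 13 (not isolated)
Conditions: TBSOTf, TMEDA, Et2O, 0 °C → rt; then TMEDA, n-BuLi (excess), −78 °C; TMSCl, −78 °C → rt; aq. NaHSO4
Reagents that add atoms: chlorotrimethylsilane, C[Si](C)(C)Cl
Why: Directed ortho-metalation; transient N-silylation prevents loss of isocyanate from the N–H carbamate, the carbamate and benzyloxy groups together direct n-BuLi to C2 between them, and TMSCl quenches the aryllithium. The N-silyl group is hydrolysed in the acidic work-up.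

Step 7
Reactants: 14 3-(benzyloxy)-2-(trimethylsilyl)phenyl isopropylcarbamate
Product: 16 3-(benzyloxy)-2-(trimethylsilyl)phenyl trifluoromethanesulfonate, via 3-(benzyloxy)-2-(trimethylsilyl)phenol 15 (not isolated)
Conditions: DBU, Et2NH, MeCN, 40 °C; then PhNTf2, rt
Reagents that add atoms: N-phenylbis(trifluoromethanesulfonimide), O=S(=O)(N(c1ccccc1)S(=O)(=O)C(F)(F)F)C(F)(F)F
Why: E1cB cleavage of the N-monoalkyl carbamate (loss of isopropyl isocyanate, trapped by Et2NH as a urea) gives the phenoxide, which PhNTf2 triflates in the same flask; this is the standard close of the carbamate route to ortho-silylaryl triflates.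

Step 8
Reactants: 16 3-(benzyloxy)-2-(trimethylsilyl)phenyl trifluoromethanesulfonate; 8 (R)-1-(4,5-dimethoxynaphthalen-1-yl)-3-hydroxybutan-1-one
Product: 19 (2R)-5-(benzyloxy)-4-(4,5-dimethoxynaphthalen-1-yl)-2-methylchroman-4-ol (both C4 epimers), via 3-(benzyloxy)benzyne 17 (not isolated), via ortho-cesio aryl ether 18 (not isolated)
Conditions: CsF (3 equiv), 16 (1.5 equiv), THF, 40 °C
Reagents that add atoms: none
Why: Proposed new method: fluoride attacks silicon in 16 and the ortho triflate leaves, releasing aryne 17; the fluoride-activated hydroxyl of 8 adds to the aryne carbon meta to the benzyloxy group (O1–C8a) to give aryl anion 18, which adds to the naphthyl ketone (C4–C4a) before it is protonated. The closest known reaction type is the aryne insertion annulation of ortho-hydroxyaryl aldehydes, ketones and esters (phenol O-arylation, then carbonyl capture, to xanthenols and xanthones); an aliphatic beta-hydroxy ketone as the partner is the untested element. The pyran ring closes by a 6-exo-trig addition of the aryl anion to the carbonyl group through a chair-like array with the C2 methyl equatorial. C2 is carried over from 8 with retention because its C–O bond is never broken; the new C4 carbinol centre is not controlled and need not be, since step 9 ionizes it. The selectivity the step needs is regiochemical, and the benzyloxy group secures it: by induction and by distorting the aryne it makes the remote carbon the electrophilic one and places the carbanion next to itself, between two oxygens, which is the C8a/C4a assignment of the target. Chemoselectivity against retro-aldol cleavage and dehydration of 8 rests on the low basicity of CsF suspended in THF, on a solvent that offers 18 no acidic proton, and on an excess of 16 so that O-arylation outruns the side reactions.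

Step 9
Reactants: 19 (2R)-5-(benzyloxy)-4-(4,5-dimethoxynaphthalen-1-yl)-2-methylchroman-4-ol (both C4 epimers)
Product: 20 (2R)-5-(benzyloxy)-4-(4,5-dimethoxynaphthalen-1-yl)-2-methylchroman (C4 epimer mixture, expected to be rich in the cis (2R,4R) isomer)
Conditions: Et3SiH, CF3CO2H, CH2Cl2, −40 → 0 °C
Reagents that add atoms: none
Why: Ionic hydrogenation; the acid ionizes the tertiary, doubly benzylic carbinol to a cation stabilized by both oxygenated aryl groups, and Et3SiH transfers hydride to C4, so both epimers of 19 converge. Axial hydride delivery on the half-chair with methyl equatorial should favour the cis isomer, but the ratio does not matter because step 10 equilibrates C4.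

Step 10
Reactants: 20 (2R)-5-(benzyloxy)-4-(4,5-dimethoxynaphthalen-1-yl)-2-methylchroman (C4 epimer mixture)
Product: 21 (2R,4S)-5-(benzyloxy)-4-(4,5-dimethoxynaphthalen-1-yl)-2-methylchroman (2,4-trans)
Conditions: KOtBu, DMSO (degassed, Ar), rt → 50 °C; AcOH quench
Reagents that add atoms: none
Why: Base-mediated epimerization of a doubly benzylic methine by reversible deprotonation at C4; C4 is set under thermodynamic control by C2, because with methyl equatorial the trans isomer holds the naphthyl pseudoaxial and clear of the peri benzyloxy group. C2 has no acidic hydrogen and stays (R); the phenol is kept benzylated so that no phenoxide lowers the acidity of C4–H.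

Step 11
Reactants: 21 (2R,4S)-5-(benzyloxy)-4-(4,5-dimethoxynaphthalen-1-yl)-2-methylchroman
Product: 22 Cladonaphchrom A, (2R,4S)-4-(4,5-dimethoxynaphthalen-1-yl)-2-methylchroman-5-ol
Conditions: H2 (1 atm), Pd/C, EtOAc–EtOH, rt
Reagents that add atoms: none
Why: Hydrogenolysis of the benzyl aryl ether; the methyl ethers, the non-benzylic C2–O1 ether and the C4 methine are inert under these conditions, and stopping at consumption of 21 should avoid reduction of the naphthalene.

## Compound list

1 | naphthalene-1,8-diol | Oc1cccc2cccc(O)c12 | starting material
2 | 1,8-dimethoxynaphthalene | COc1cccc2cccc(OC)c12 | intermediate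
3 | 4-bromo-1,8-dimethoxynaphthalene | COc1cccc2c(Br)ccc(OC)c12 | intermediate
4 | ethyl (R)-3-hydroxybutanoate | CCOC(=O)C[C@@H](C)O | starting material
5 | (R)-3-hydroxy-N-methoxy-N-methylbutanamide | CON(C)C(=O)C[C@@H](C)O | intermediate
6 | (4,5-dimethoxynaphthalen-1-yl)lithium (not isolated) | COc1cccc2c([Li])ccc(OC)c12 | intermediate
7 | chloromagnesium (R)-4-[methoxy(methyl)amino]-4-oxobutan-2-olate (not isolated) | CON(C)C(=O)C[C@@H](C)O[Mg]Cl | intermediate
8 | (R)-1-(4,5-dimethoxynaphthalen-1-yl)-3-hydroxybutan-1-one | COc1cccc2c(C(=O)C[C@@H](C)O)ccc(OC)c12 | intermediate
9 | 3-(benzyloxy)phenol | Oc1cccc(OCc2ccccc2)c1 | starting material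
10 | 3-(benzyloxy)phenyl isopropylcarbamate | CC(C)NC(=O)Oc1cccc(OCc2ccccc2)c1 | intermediate
11 | 3-(benzyloxy)phenyl N-(tert-butyldimethylsilyl)-N-isopropylcarbamate (not isolated) | CC(C)N(C(=O)Oc1cccc(OCc2ccccc2)c1)[Si](C)(C)C(C)(C)C | intermediate
12 | 3-(benzyloxy)-2-lithiophenyl N-(tert-butyldimethylsilyl)-N-isopropylcarbamate (not isolated) | CC(C)N(C(=O)Oc1cccc(OCc2ccccc2)c1[Li])[Si](C)(C)C(C)(C)C | intermediate
13 | 3-(benzyloxy)-2-(trimethylsilyl)phenyl N-(tert-butyldimethylsilyl)-N-isopropylcarbamate (not isolated) | CC(C)N(C(=O)Oc1cccc(OCc2ccccc2)c1[Si](C)(C)C)[Si](C)(C)C(C)(C)C | intermediate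
14 | 3-(benzyloxy)-2-(trimethylsilyl)phenyl isopropylcarbamate | CC(C)NC(=O)Oc1cccc(OCc2ccccc2)c1[Si](C)(C)C | intermediate
15 | 3-(benzyloxy)-2-(trimethylsilyl)phenol (not isolated) | C[Si](C)(C)c1c(O)cccc1OCc1ccccc1 | intermediate
16 | 3-(benzyloxy)-2-(trimethylsilyl)phenyl trifluoromethanesulfonate | C[Si](C)(C)c1c(OCc2ccccc2)cccc1OS(=O)(=O)C(F)(F)F | intermediate
17 | 3-(benzyloxy)benzyne (not isolated) | C1#CC(OCc2ccccc2)=CC=C1 | intermediate
18 | [2-(benzyloxy)-6-{[(2R)-4-(4,5-dimethoxynaphthalen-1-yl)-4-oxobutan-2-yl]oxy}phenyl]cesium (not isolated) | COc1cccc2c(C(=O)C[C@@H](C)Oc3cccc(OCc4ccccc4)c3[Cs])ccc(OC)c12 | intermediate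
19 | (2R)-5-(benzyloxy)-4-(4,5-dimethoxynaphthalen-1-yl)-2-methylchroman-4-ol, both C4 epimers | COc1cccc2c(C3(O)C[C@@H](C)Oc4cccc(OCc5ccccc5)c43)ccc(OC)c12 | intermediate
20 | (2R)-5-(benzyloxy)-4-(4,5-dimethoxynaphthalen-1-yl)-2-methylchroman, C4 epimer mixture | COc1cccc2c(C3C[C@@H](C)Oc4cccc(OCc5ccccc5)c43)ccc(OC)c12 | intermediate
21 | (2R,4S)-5-(benzyloxy)-4-(4,5-dimethoxynaphthalen-1-yl)-2-methylchroman | COc1cccc2c([C@@H]3C[C@@H](C)Oc4cccc(OCc5ccccc5)c43)ccc(OC)c12 | intermediate
22 | Cladonaphchrom A, (2R,4S)-4-(4,5-dimethoxynaphthalen-1-yl)-2-methylchroman-5-ol | COc1cccc2c([C@@H]3C[C@@H](C)Oc4cccc(O)c43)ccc(OC)c12 | target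

## Step count and risks

Total steps: 11. Longest linear sequence: 7 (steps 1, 2, 4, 8, 9, 10, 11, or equally steps 5, 6, 7, 8, 9, 10, 11).

**Step 8 (key step, proposed new method).**
- What may go wrong: retro-aldol cleavage or dehydration of 8 before O-arylation, because fluoride in an aprotic solvent is basic enough to form the aldolate. Alternatively, protonation of aryl anion 18 before carbonyl capture, or its internal proton abstraction from the C3 methylene, would leave an uncyclized aryl ether.
- Fallback (known reactions only): it sets out from amide 5 (as 7) and bromide 3 (as 6) and returns at 19. 1-(Benzyloxy)-3-fluorobenzene F1 is lithiated between fluorine and oxygen (n-BuLi, THF, −78 °C) to [2-(benzyloxy)-6-fluorophenyl]lithium F2. This is acylated with 7 to (R)-1-[2-(benzyloxy)-6-fluorophenyl]-3-hydroxybutan-1-one F3, which forms C4–C4a. The hydroxyl then displaces the ketone-activated ortho fluoride in an intramolecular nucleophilic aromatic substitution (K2CO3, DMF, rt, short contact) to give (R)-5-(benzyloxy)-2-methylchroman-4-one F4, forming O1–C8a with retention at C2. Addition of aryllithium 6 at −78 °C gives 19.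

**Step 10.**
- What may go wrong: slow or incomplete proton exchange at the crowded methine, an equilibrium less one-sided than assumed, or autoxidation of the benzylic carbanion by traces of oxygen.
- Fallback: the aryl group is brought in as the nucleophile instead of hydride. It sets out from 5 (through (R)-5-(benzyloxy)-2-methylchroman-4-one F4, made as described under step 8) and from 2, and returns at 21. F4 is reduced with NaBH4 to (2R)-5-(benzyloxy)-2-methylchroman-4-ol F5. F5 is ionized with BF3·OEt2 in CH2Cl2 at low temperature in the presence of 2, which is alkylated at C4 (para to methoxy) in a Friedel–Crafts reaction. The arene should enter the chromanyl cation anti to the C2 methyl, giving the trans isomer 21 under kinetic control.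

**Step 9.**
- What may go wrong: the cation is diverted before hydride transfer, by elimination to the chromene without re-protonation, by Friedel–Crafts attack on the benzyl ring, or by acid loss of the benzyl group.
- Fallback: it sets out from 19 and returns at 20. 19 is dehydrated under basic conditions (MsCl, Et3N, CH2Cl2) to (R)-5-(benzyloxy)-4-(4,5-dimethoxynaphthalen-1-yl)-2-methyl-2H-chromene F6, handled with exclusion of light. The trisubstituted double bond is then hydrogenated homogeneously (H2, [Ir(cod)(PCy3)(py)]PF6, CH2Cl2), which leaves the benzyl ether and should deliver hydrogen anti to the C2 methyl, giving cis-rich 20 for step 10.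

**Step 4.**
- What may go wrong: incomplete addition to the alkoxide-bearing amide (aggregation, proton transfer to 6), or retro-aldol cleavage if the chelate collapses before the quench.
- Fallback: it sets out from 5 and returns at 8. 5 is silylated (TBSCl, imidazole, DMF) to (R)-3-[(tert-butyldimethylsilyl)oxy]-N-methoxy-N-methylbutanamide F7. Addition of 6 gives (R)-3-[(tert-butyldimethylsilyl)oxy]-1-(4,5-dimethoxynaphthalen-1-yl)butan-1-one F8, and HF·pyridine in THF releases 8.

## Further compounds

F1 | step 8 | 1-(benzyloxy)-3-fluorobenzene | Fc1cccc(OCc2ccccc2)c1
F2 | step 8 | [2-(benzyloxy)-6-fluorophenyl]lithium | [Li]c1c(F)cccc1OCc1ccccc1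
F3 | step 8 | (R)-1-[2-(benzyloxy)-6-fluorophenyl]-3-hydroxybutan-1-one | O=C(C[C@@H](C)O)c1c(F)cccc1OCc1ccccc1
F4 | step 8 | (R)-5-(benzyloxy)-2-methylchroman-4-one | O=C1C[C@@H](C)Oc2cccc(OCc3ccccc3)c21
F5 | step 10 | (2R)-5-(benzyloxy)-2-methylchroman-4-ol, C4 epimers | OC1C[C@@H](C)Oc2cccc(OCc3ccccc3)c21
F6 | step 9 | (R)-5-(benzyloxy)-4-(4,5-dimethoxynaphthalen-1-yl)-2-methyl-2H-chromene | COc1cccc2c(C3=C[C@@H](C)Oc4cccc(OCc5ccccc5)c43)ccc(OC)c12
F7 | step 4 | (R)-3-[(tert-butyldimethylsilyl)oxy]-N-methoxy-N-methylbutanamide | CON(C)C(=O)C[C@@H](C)O[Si](C)(C)C(C)(C)C
F8 | step 4 | (R)-3-[(tert-butyldimethylsilyl)oxy]-1-(4,5-dimethoxynaphthalen-1-yl)butan-1-one | COc1cccc2c(C(=O)C[C@@H](C)O[Si](C)(C)C(C)(C)C)ccc(OC)c12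
A1 | alternative 1 | 1-[(2R)-5-(benzyloxy)-2-methylchroman-4-yl]-5-(4,4,5,5-tetramethyl-1,3,2-dioxaborolan-2-yl)-1,4-epoxy-1,4-dihydronaphthalene (2,4-trans chroman, one bridgehead diastereomer) | CC1(C)OB(OC1(C)C)c5cccc6c5[C@@H]7C=C[C@]6(O7)[C@@H]3C[C@@H](C)Oc4cccc(OCc8ccccc8)c43
A2 | alternative 1 | (2R,4R)-5-(benzyloxy)-4-(furan-2-yl)-2-methylchroman (2,4-trans) | o1cccc1[C@@H]2C[C@@H](C)Oc3cccc(OCc4ccccc4)c32
A3 | alternative 1 | 3-(4,4,5,5-tetramethyl-1,3,2-dioxaborolan-2-yl)benzyne | CC1(C)OB(OC1(C)C)C2=CC=CC#C2
A4 | alternative 2 | 4-(4,5-dimethoxynaphthalen-1-yl)-2-methoxy-2-methylchroman-5-ol (C4 as in 22) | COc1cccc2c([C@@H]3C[C@](C)(OC)Oc4cccc(O)c43)ccc(OC)c12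
A5 | alternative 2 | (2,6-dihydroxyphenyl)(4,5-dimethoxynaphthalen-1-yl)methanol | COc1cccc2c(C(O)c3c(O)cccc3O)ccc(OC)c12
A6 | alternative 2 | 6-[(4,5-dimethoxynaphthalen-1-yl)methylidene]-5-hydroxycyclohexa-2,4-dien-1-one (ortho-quinone methide) | COc1cccc2c(C=C3C(=O)C=CC=C3O)ccc(OC)c12
A7 | alternative 2 | 2-methoxypropene | COC(C)=C
A8 | alternative 3 | (2R,4S)-4-(4,5-dimethoxynaphthalen-1-yl)-2-methylchroman-5-yl pivalate | COc1cccc2c([C@@H]3C[C@@H](C)Oc4cccc(OC(=O)C(C)(C)C)c43)ccc(OC)c12
A9 | alternative 3 | 3-hydroxy-2-vinylphenyl pivalate | C=Cc1c(O)cccc1OC(=O)C(C)(C)C
A10 | alternative 3 | acetaldehyde | CC=O
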